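The numbers of this flask stand for no real mixture; what happens was integrated by code.

Time comes first: this flask runs for 1.5 h, and I want what stands when that time ends.

    crystals ⇌ target, rate k1*(cs1 - [target]) while solid is left; crystals form when [target] > cs1 (cs1 = 0.068 M, k1 = 1.8 /min)
    solid substrate ⇌ dissolved substrate, rate k2*(cs2 - [dissolved substrate]) while solid is left; crystals form when [dissolved substrate] > cs2 (cs2 = 0.062 M, k2 = 0.10 /min)
    target ⇌ isomer of the product (K3 = 0.41, k3 = 0.50 /min)
    dissolved substrate + coupling partner → target (k4 = 12 /M/min)
    coupling partner ⇌ dormant form (K5 = 1.5, k5 = 0.23 /min)
solid substrate 0.16 M; coupling partner 2.50 equiv; time 1.5 h
- north-east: doubling the solubility in step 2, all else as stated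
- south: doubling the dissolution coefficient of step 2, all else as stated
- north-west: doubling the dissolution coefficient of step 1, all else as stated
- south-east: doubling the amount of coupling partner, all else as stated
1. the target and crystals together standing at 1.5 h, as a percentage of the solid substrate charged
2. concentration of dissolved substrate in solution at 25 min, in percent of saturation
3. the change that raises the amount of target and crystals together at 1.5 h, in percent of the solid substrate charged most ("none" if none brings more than 2 percentage points) (north-east / south / north-west / south-east / none)
4. amount of target and crystals together at 1.5 h, in percent of the solid substrate charged, after north-west
- what is said of target includes crystals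
- solid substrate, crystals is a solid; its amount is given per volume of the solution
- at the start none of the solid substrate is in solution
- dissolved substrate means what is dissolved; the solid is not counted in it
- run time (flask): 1.5 h

The crystals' line gives a ceiling: while crystals stand, dissolved target sits at its solubility s = 0.068 M. But crystals need supply, and the solid's line delivers at most 0.006200 M/min, so the charge c needs at least 25.8 min, which is less than the run. The isomer's line ties isomer to dissolved target with K = 0.41, and its relaxation half-life of 0.403 min is shorter than the run, so I take that ratio as met at the end. Dissolved substrate has a half-life of 0.14 min against the coupling partner as charged, shorter than the dissolving time, so it should stay well below saturation. The dormant form relaxes with a half-life of 1.81 min, shorter than the run, and the partner charged, 0.400 M, exceeds the substrate.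

So I read the end as thermodynamic control. With the whole charge coupled, the isomer ratio met and no crystals, dissolved target is c/(1 + K), and this reaches s at the crossing charge c* = s(1 + K) = 0.0959 M. Under those same conditions, isomer takes a fixed share of the charge below c*; above it, isomer stops at Ks and the excess crystallises. This flask lies above, so I commit to y = 1 − Ks/c = 82.6 %. That expression holds no rate and no partner amount, so I expect none of the changes to pass 2 percentage points. For sat I reckon nothing beyond a low value.

The forecast gives y 82.6 %, sat 8.1 %, best none and yb 82.6 %, with “target held at its 0.068 M solubility”.

The simulation gives y 82.6 %, sat 7.95 %, best none and yb 82.6 %; the gains are north-east 0 points, south 0 points, north-west 0 points and south-east 0 points.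

In this flask the excess over the crossing is 40.1 % of the charge, and crystals stand at 40.1 % at 1.50 h. The neighbour flask charged with 0.064 M lies below the crossing, so the same reckoning gives it no crystals and target at 1/(1 + K) = 70.9 % of its charge. That neighbour reads y 70.9 % at 1.50 h, with crystals at 0 % and isomer at 29.1 %.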